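The target is achiral, so only connectivity has to be built. Ring C is taken apart across two bonds, C3–C4 and O1–C2, which uses the fact that C4 and O1 hang on neighbouring carbons (C4a and C8a) of the fully oxygenated ring A, while C2–C3 is a two-carbon unit carrying ring B at C3. A single condensation joins salicylaldehyde 11 (formyl carbon = C4, its only free ortho-hydroxyl = O1, remaining phenols benzylated, 6-OMe in place) with morpholine enamine 17 of the ring-B arylacetaldehyde (C2 and C3), making both bonds and the pyran ring as a 2-morpholinochroman-4-ol. Oxidation, loss of morpholine and hydrogenolysis finish the isoflavone.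

Key step: step 12

Remark on the chemistry: the target has no stereocentre, so no configuration has to be set; the three stereocentres created in step 12 are removed again in step 13.

Step 1
Reactants: 1 2-methoxyresorcinol
Product: 2 1,3-bis(benzyloxy)-2-methoxybenzene
Conditions: BnBr (2.2 equiv), K2CO3, DMF, 60 °C
Reagents that add atoms: benzyl bromide, BrCc1ccccc1
Why: Williamson ether synthesis on both phenols of a symmetrical diol, so no selectivity question arises.

Step 2
Reactants: 2 1,3-bis(benzyloxy)-2-methoxybenzene
Product: 4 2,4-bis(benzyloxy)-3-methoxybenzaldehyde, via aryl iminium salt 3 (not isolated)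
Conditions: POCl3, DMF, 0 → 70 °C; then H2O, rt
Reagents that add atoms: N,N-dimethylformamide, CN(C)C=O; water, O
Why: Vilsmeier–Haack formylation should occur at C4 (equivalent to C6 by symmetry), which is para to one benzyloxy group and ortho to the other, whereas C5 is activated only by the twisted 2-methoxy group; water hydrolyses the iminium salt.

Step 3
Reactants: 4 2,4-bis(benzyloxy)-3-methoxybenzaldehyde
Product: 6 2,4-bis(benzyloxy)-3-methoxyphenol, via aryl formate 5 (not isolated)
Conditions: mCPBA, CH2Cl2, 0 °C → rt; then K2CO3 (cat.), MeOH, rt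
Reagents that add atoms: mCPBA, OOC(=O)c1cccc(Cl)c1
Why: Baeyer–Villiger oxidation of a benzaldehyde with ortho and para alkoxy donors proceeds by aryl migration to the formate (a Dakin-type result that does not need a free hydroxyl), and mild methanolysis then frees the phenol without touching the benzyl ethers.

Step 4
Reactants: 6 2,4-bis(benzyloxy)-3-methoxyphenol
Product: 7 3,5-bis(benzyloxy)-2-hydroxy-4-methoxybenzaldehyde
Conditions: MgCl2, Et3N, (CH2O)n, MeCN, reflux
Reagents that add atoms: paraformaldehyde (as formaldehyde), C=O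
Why: Casnati–Skattebøl ortho-formylation delivers formaldehyde inside the magnesium phenoxide chelate only to a carbon ortho to the hydroxyl, and C6 is the single free ortho position, so the other free ring carbon is left alone.

Step 5
Reactants: 7 3,5-bis(benzyloxy)-2-hydroxy-4-methoxybenzaldehyde
Product: 8 2,3,5-tris(benzyloxy)-4-methoxybenzaldehyde
Conditions: BnBr, K2CO3, DMF, 60 °C
Reagents that add atoms: benzyl bromide, BrCc1ccccc1
Why: Williamson ether synthesis; the hydrogen-bonded ortho-hydroxyl of a salicylaldehyde is alkylated cleanly as its potassium phenoxide in DMF.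

Step 6
Reactants: 8 2,3,5-tris(benzyloxy)-4-methoxybenzaldehyde
Product: 10 2,3,5-tris(benzyloxy)-4-methoxyphenol, via aryl formate 9 (not isolated)
Conditions: mCPBA, CH2Cl2, 0 °C → rt; then K2CO3 (cat.), MeOH, rt
Reagents that add atoms: mCPBA, OOC(=O)c1cccc(Cl)c1
Why: Baeyer–Villiger oxidation with aryl migration, favoured by the ortho-benzyloxy and para-methoxy donors, followed by formate methanolysis, places the fifth oxygen on the ring as the only free phenol.

Step 7
Reactants: 10 2,3,5-tris(benzyloxy)-4-methoxyphenol
Product: 11 3,4,6-tris(benzyloxy)-2-hydroxy-5-methoxybenzaldehyde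
Conditions: MgCl2, Et3N, (CH2O)n, MeCN, reflux
Reagents that add atoms: paraformaldehyde (as formaldehyde), C=O
Why: Casnati–Skattebøl ortho-formylation again; the last unsubstituted ring carbon is ortho to the free hydroxyl, so the formyl group can enter only there and the hydroxyl that will become O1 stays free.

Step 8
Reactants: 12 3-hydroxy-4,5-dimethoxybenzaldehyde
Product: 13 3-(benzyloxy)-4,5-dimethoxybenzaldehyde
Conditions: BnBr, K2CO3, DMF, rt → 50 °C
Reagents that add atoms: benzyl bromide, BrCc1ccccc1
Why: Williamson ether synthesis on the single phenol, giving the same protecting group as on ring A so that one final operation removes all of them.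

Step 9
Reactants: 13 3-(benzyloxy)-4,5-dimethoxybenzaldehyde
Product: 14 1-(benzyloxy)-2,3-dimethoxy-5-(2-methoxyethenyl)benzene (E/Z mixture)
Conditions: Ph3P(CH2OMe)Cl, KOtBu, THF, 0 °C → rt
Reagents that add atoms: (methoxymethyl)triphenylphosphonium chloride, COC[P+](c1ccccc1)(c1ccccc1)c1ccccc1.[Cl-]
Why: Wittig methoxymethylenation adds the one carbon needed for the homologated aldehyde; the double-bond geometry is irrelevant because both isomers hydrolyse to the same product.

Step 10
Reactants: 14 1-(benzyloxy)-2,3-dimethoxy-5-(2-methoxyethenyl)benzene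
Product: 15 2-[3-(benzyloxy)-4,5-dimethoxyphenyl]acetaldehyde
Conditions: 2 M HCl, THF, 50 °C
Reagents that add atoms: water, O
Why: Acid-catalysed enol ether hydrolysis (C-protonation, hemiacetal, loss of methanol) should give the arylacetaldehyde, which is used at once because such aldehydes self-condense; aryl benzyl and methyl ethers are stable to dilute acid.

Step 11
Reactants: 15 2-[3-(benzyloxy)-4,5-dimethoxyphenyl]acetaldehyde; 16 morpholine
Product: 17 (E)-4-{2-[3-(benzyloxy)-4,5-dimethoxyphenyl]ethenyl}morpholine
Conditions: morpholine (1.5 equiv), 4 Å MS, toluene, 0 °C → rt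
Reagents that add atoms: none
Why: Enamine condensation of an aldehyde with a secondary amine, driven by water removal and by conjugation with the aryl ring, should give the E isomer as the less hindered, thermodynamically preferred styrene-type geometry.

Step 12
Reactants: 11 3,4,6-tris(benzyloxy)-2-hydroxy-5-methoxybenzaldehyde; 17 (E)-4-{2-[3-(benzyloxy)-4,5-dimethoxyphenyl]ethenyl}morpholine
Product: 18 5,7,8-tris(benzyloxy)-3-[3-(benzyloxy)-4,5-dimethoxyphenyl]-6-methoxy-2-(morpholin-4-yl)chroman-4-ol (racemic mixture of C2/C3/C4 diastereomers)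
Conditions: 17 (1.5 equiv), dry toluene, Ar, rt → 50 °C
Reagents that add atoms: none
Why: The β-carbon of enamine 17, which already carries ring B, adds to the formyl carbon of 11 (activated by the hydrogen bond from the ortho-hydroxyl) to form C3–C4 and leave an iminium ion at C2, and the neighbouring phenol oxygen then adds to that iminium carbon to form O1–C2. The closest known reaction type is the condensation of salicylaldehydes with aldehyde enamines to 2-aminochroman-4-ols, an enamine aldol addition followed by N,O-acetal formation. The pyran ring closes in a 6-exo-trig mode, the C=N+ bond lying outside the new ring. C2, C3 and C4 arise under substrate control only, the reversible additions being expected to favour the all-trans arrangement, and none needs to be controlled because step 13 makes all three planar. Regiochemistry is the one issue, namely whether the oxygen next to C8 or the one next to C6 ends up in the pyran ring; because 11 carries a free OH only at the position flanked by the 3-benzyloxy group and a benzyl ether at the other ortho site, closure can give only the 6-methoxy-5,7,8-trioxygenated chromane and not its 8-methoxy isomer.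

Step 13
Reactants: 18 5,7,8-tris(benzyloxy)-3-[3-(benzyloxy)-4,5-dimethoxyphenyl]-6-methoxy-2-(morpholin-4-yl)chroman-4-ol
Product: 20 5,7,8-tris(benzyloxy)-3-[3-(benzyloxy)-4,5-dimethoxyphenyl]-6-methoxy-4H-chromen-4-one, via 2-morpholinochroman-4-one 19 (not isolated)
Conditions: DMP, pyridine, CH2Cl2, 0 °C → rt; then TsOH·H2O (excess over pyridine), rt
Reagents that add atoms: none
Why: Dess–Martin oxidation of the secondary benzylic alcohol is run with pyridine buffer so that the acid-labile, electron-rich carbinol is not ionised before it is oxidised; acid then protonates the nitrogen and the N,O-acetal carbon loses morpholine together with the acidic C3–H (β-elimination of a Mannich-type base), which creates the C2=C3 bond of the chromone and removes all three stereocentres.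

Step 14
Reactants: 20 5,7,8-tris(benzyloxy)-3-[3-(benzyloxy)-4,5-dimethoxyphenyl]-6-methoxy-4H-chromen-4-one
Product: 21 5,7,8,3'-tetrahydroxy-6,4',5'-trimethoxyisoflavone
Conditions: H2 (1 atm), 10% Pd/C, EtOAc–MeOH, rt; filtration and isolation under Ar
Reagents that add atoms: none
Why: Catalytic hydrogenolysis should cleave the four aryl benzyl ethers much faster than it reduces the C2=C3 bond of the pyranone and leaves the three methyl ethers intact; it is stopped at complete debenzylation and worked up without air because the 5,7,8-trihydroxy ring is easily oxidised.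

Compound list
1 | 2-methoxyresorcinol (2-methoxybenzene-1,3-diol) | COc1c(O)cccc1O | starting material
2 | 1,3-bis(benzyloxy)-2-methoxybenzene | COc1c(OCc2ccccc2)cccc1OCc1ccccc1 | intermediate
3 | N-[2,4-bis(benzyloxy)-3-methoxybenzylidene]-N-methylmethanaminium dichlorophosphate | C[N+](C)=Cc1ccc(OCc2ccccc2)c(OC)c1OCc1ccccc1.[O-]P(Cl)(Cl)=O | intermediate (not isolated)
4 | 2,4-bis(benzyloxy)-3-methoxybenzaldehyde | O=Cc1ccc(OCc2ccccc2)c(OC)c1OCc1ccccc1 | intermediate
5 | 2,4-bis(benzyloxy)-3-methoxyphenyl formate | O=COc1ccc(OCc2ccccc2)c(OC)c1OCc1ccccc1 | intermediate (not isolated)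
6 | 2,4-bis(benzyloxy)-3-methoxyphenol | Oc1ccc(OCc2ccccc2)c(OC)c1OCc1ccccc1 | intermediate
7 | 3,5-bis(benzyloxy)-2-hydroxy-4-methoxybenzaldehyde | O=Cc1cc(OCc2ccccc2)c(OC)c(OCc2ccccc2)c1O | intermediate
8 | 2,3,5-tris(benzyloxy)-4-methoxybenzaldehyde | O=Cc1cc(OCc2ccccc2)c(OC)c(OCc2ccccc2)c1OCc1ccccc1 | intermediate
9 | 2,3,5-tris(benzyloxy)-4-methoxyphenyl formate | O=COc1cc(OCc2ccccc2)c(OC)c(OCc2ccccc2)c1OCc1ccccc1 | intermediate (not isolated)
10 | 2,3,5-tris(benzyloxy)-4-methoxyphenol | Oc1cc(OCc2ccccc2)c(OC)c(OCc2ccccc2)c1OCc1ccccc1 | intermediate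
11 | 3,4,6-tris(benzyloxy)-2-hydroxy-5-methoxybenzaldehyde | O=Cc1c(O)c(OCc2ccccc2)c(OCc2ccccc2)c(OC)c1OCc1ccccc1 | intermediate
12 | 3-hydroxy-4,5-dimethoxybenzaldehyde | COc1cc(C=O)cc(O)c1OC | starting material
13 | 3-(benzyloxy)-4,5-dimethoxybenzaldehyde | COc1cc(C=O)cc(OCc2ccccc2)c1OC | intermediate
14 | 1-(benzyloxy)-2,3-dimethoxy-5-(2-methoxyethenyl)benzene (E/Z mixture, geometry not defined) | COC=Cc1cc(OC)c(OC)c(OCc2ccccc2)c1 | intermediate
15 | 2-[3-(benzyloxy)-4,5-dimethoxyphenyl]acetaldehyde | O=CCc1cc(OC)c(OC)c(OCc2ccccc2)c1 | intermediate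
16 | morpholine | C1COCCN1 | starting material
17 | (E)-4-{2-[3-(benzyloxy)-4,5-dimethoxyphenyl]ethenyl}morpholine | COc1cc(/C=C/N2CCOCC2)cc(OCc2ccccc2)c1OC | intermediate
18 | 5,7,8-tris(benzyloxy)-3-[3-(benzyloxy)-4,5-dimethoxyphenyl]-6-methoxy-2-(morpholin-4-yl)chroman-4-ol (racemic diastereomer mixture, C2/C3/C4 not defined) | OC1c2c(OCc3ccccc3)c(OC)c(OCc3ccccc3)c(OCc3ccccc3)c2OC(N2CCOCC2)C1c1cc(OCc2ccccc2)c(OC)c(OC)c1 | intermediate
19 | 5,7,8-tris(benzyloxy)-3-[3-(benzyloxy)-4,5-dimethoxyphenyl]-6-methoxy-2-(morpholin-4-yl)chroman-4-one (racemic diastereomer mixture, C2/C3 not defined) | O=C1c2c(OCc3ccccc3)c(OC)c(OCc3ccccc3)c(OCc3ccccc3)c2OC(N2CCOCC2)C1c1cc(OCc2ccccc2)c(OC)c(OC)c1 | intermediate (not isolated)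
20 | 5,7,8-tris(benzyloxy)-3-[3-(benzyloxy)-4,5-dimethoxyphenyl]-6-methoxy-4H-chromen-4-one | O=c1c(-c2cc(OC)c(OC)c(OCc3ccccc3)c2)coc2c(OCc3ccccc3)c(OCc3ccccc3)c(OC)c(OCc3ccccc3)c12 | intermediate
21 | 5,7,8,3'-tetrahydroxy-6,4',5'-trimethoxyisoflavone (achiral) | COc1cc(-c2coc3c(O)c(O)c(OC)c(O)c3c2=O)cc(O)c1OC | target

Total step count: 14 (steps 1–7 for ring A, steps 8–11 for the ring-B enamine, steps 12–14 for the union and finish).
Longest linear sequence: 10 steps (steps 1–7, then 12, 13 and 14, from 2-methoxyresorcinol).

Steps most likely to fail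

Step 12 (key annulation). The enamine may add too slowly or reversibly to a formyl group that is flanked by two ortho oxygens and deactivated by three donor substituents, so that hydrolysis or self-condensation of the enamine outruns ring closure. The fallback sets out from 13 and 11 and comes back at 20, so it bypasses step 13 as well. It makes the C3–C4 bond with a benzylic organometallic and inserts C2 afterwards as a one-carbon unit. Aldehyde 13 is reduced with NaBH4 in MeOH to [3-(benzyloxy)-4,5-dimethoxyphenyl]methanol F1, which conc. HCl in CH2Cl2 should convert into 1-(benzyloxy)-5-(chloromethyl)-2,3-dimethoxybenzene F2. Slow addition of F2 to magnesium in THF should give [3-(benzyloxy)-4,5-dimethoxybenzyl]magnesium chloride F3. Salicylaldehyde 11 is first turned into its magnesium phenoxide (i-PrMgCl, 1 equiv) and then treated with F3, which should give racemic 1-[3,4,6-tris(benzyloxy)-2-hydroxy-5-methoxyphenyl]-2-[3-(benzyloxy)-4,5-dimethoxyphenyl]ethanol F4. Oxidation of this benzylic alcohol with activated MnO2 in CH2Cl2 should give the deoxybenzoin 1-[3,4,6-tris(benzyloxy)-2-hydroxy-5-methoxyphenyl]-2-[3-(benzyloxy)-4,5-dimethoxyphenyl]ethanone F5. Heating F5 with DMF dimethyl acetal in toluene should form the enaminone 3-(dimethylamino)-1-[3,4,6-tris(benzyloxy)-2-hydroxy-5-methoxyphenyl]-2-[3-(benzyloxy)-4,5-dimethoxyphenyl]prop-2-en-1-one F6, which closes by conjugate addition of the phenol and loss of dimethylamine to 20.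

Step 7 (last ortho-formylation). Hydroxymethylation at the final ring position may stall, because that carbon is flanked by the phenoxide and a benzyloxy group and the neighbouring ether oxygens can tie up the magnesium. The fallback sets out from 10 and comes back at 11. It is a Vilsmeier–Haack formylation of the free phenol (POCl3, DMF, MeCN, 0 °C → rt, then water), in which a small preformed chloroiminium electrophile attacks the only unsubstituted, triply activated ring carbon without any need for a magnesium chelate. The salt formed, N-[3,4,6-tris(benzyloxy)-2-hydroxy-5-methoxybenzylidene]-N-methylmethanaminium dichlorophosphate F7, is hydrolysed on aqueous work-up to 11.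

Step 14 (global debenzylation). The C2=C3 bond of the pyranone may be reduced once the benzyl groups are gone, or the hydroquinone-type 5,8-dihydroxy ring A may be oxidised by air during catalyst filtration and isolation. The fallback goes from 20 directly to 21. It is a Lewis-acid debenzylation with BCl3 and pentamethylbenzene as benzyl-cation scavenger in CH2Cl2 at −78 °C, quenched with MeOH. No hydrogen or metal catalyst is present, the aryl methyl ethers are expected to survive at this temperature, and no new compound is formed on the way (entry F0).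

Further compounds
F1 | step 12 | [3-(benzyloxy)-4,5-dimethoxyphenyl]methanol | COc1cc(CO)cc(OCc2ccccc2)c1OC
F2 | step 12 | 1-(benzyloxy)-5-(chloromethyl)-2,3-dimethoxybenzene | COc1cc(CCl)cc(OCc2ccccc2)c1OC
F3 | step 12 | [3-(benzyloxy)-4,5-dimethoxybenzyl]magnesium chloride | COc1cc(C[Mg]Cl)cc(OCc2ccccc2)c1OC
F4 | step 12 | 1-[3,4,6-tris(benzyloxy)-2-hydroxy-5-methoxyphenyl]-2-[3-(benzyloxy)-4,5-dimethoxyphenyl]ethanol (racemic) | OC(Cc1cc(OC)c(OC)c(OCc2ccccc2)c1)c1c(O)c(OCc2ccccc2)c(OCc2ccccc2)c(OC)c1OCc1ccccc1
F5 | step 12 | 1-[3,4,6-tris(benzyloxy)-2-hydroxy-5-methoxyphenyl]-2-[3-(benzyloxy)-4,5-dimethoxyphenyl]ethanone | O=C(Cc1cc(OC)c(OC)c(OCc2ccccc2)c1)c1c(O)c(OCc2ccccc2)c(OCc2ccccc2)c(OC)c1OCc1ccccc1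
F6 | step 12 | 3-(dimethylamino)-1-[3,4,6-tris(benzyloxy)-2-hydroxy-5-methoxyphenyl]-2-[3-(benzyloxy)-4,5-dimethoxyphenyl]prop-2-en-1-one (not isolated, geometry not defined) | CN(C)C=C(C(=O)c1c(O)c(OCc2ccccc2)c(OCc2ccccc2)c(OC)c1OCc1ccccc1)c1cc(OC)c(OC)c(OCc2ccccc2)c1
F7 | step 7 | N-[3,4,6-tris(benzyloxy)-2-hydroxy-5-methoxybenzylidene]-N-methylmethanaminium dichlorophosphate (not isolated) | C[N+](C)=Cc1c(O)c(OCc2ccccc2)c(OCc2ccccc2)c(OC)c1OCc1ccccc1.[O-]P(Cl)(Cl)=O
F0 | step 14 | none | none
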